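**Plan**

- Numbering: ring C5–C10 with C10 = C(CH3)(vinyl), C9 = CH2, C8 = CH–O–acyl, C7 = CH–C11(=CH2)–C12O2H, C6 = CH–OH, C5 = CH–C4(=CH2)–C15H2OH; β is the face of the C10 methyl, which also carries C4, O6, C11 and O8.
- Retrosynthesis: cut the O8 ester (acid from the (S)-Roche ester) and reclose O6–C12 to a cis-fused α-methylene-γ-lactone; cut ring bond C7–C8; cut C6–C7 back to a Weinreb amide plus a C3 alkyne; cut C5–C10 ([3,3]); cut the ester of an (E)-allylic alcohol with itaconic anhydride.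
- Enabling feature: 6-OH and the C7 acrylic acid are cis on neighbouring ring carbons, so O6–C12 can be tied as a butenolide. Its β-carbon is C7, a radical acceptor, and C8, which carries oxygen in the target, can enter as an aldehyde-derived ketyl.
- Forward: the chain is joined by esterification and Ireland–Claisen shift (C5–C10), the butenolide is built on C6, the cyclohexane ring C5–C10 is closed last through C7–C8, and the lactone tether is opened in the final step.
- Stereochemistry: C5/C10 from the chair Ireland–Claisen of a chiral boron enolate; C6 from catalyst-controlled, Felkin-matched ketone reduction; C7 from the cis ring fusion forced by the lactone; C8 from α-face hydride delivery to the bicyclic ketone; C2′ from the (S)-Roche ester.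

Key step: step 11

Abbreviations: TBS = tert-butyldimethylsilyl; TBDPS = tert-butyldiphenylsilyl; TES = triethylsilyl; PPTS = pyridinium p-toluenesulfonate; DMAP = 4-(dimethylamino)pyridine; CDI = 1,1'-carbonyldiimidazole; TsDPEN = N-tosyl-1,2-diphenylethylenediamine.

Remark 1: the sense of asymmetric induction of the (4R,5R)-diazaborolidine bromide in step 5 is assumed from the chair model; the antipodal controller is used if the opposite enantiomer forms.

Remark 2: the target is a cis-γ-hydroxy acid and is assumed to be isolable as the free acid when kept cold and away from acid.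

**Route**

Step 1
Reactants: 1 tert-butyl(but-3-yn-1-yloxy)dimethylsilane
Product: 3 (2E)-5-(TBS-oxy)-3-methylpent-2-en-1-ol, via alkenyl(dimethyl)alane 2 (not isolated)
Conditions: AlMe3, Cp2ZrCl2 (cat.), CH2Cl2, 0 °C → rt; then (CH2O)n, THF, 0 °C → rt; aq. HCl
Reagents that add atoms: trimethylaluminium, C[Al](C)C; formaldehyde (as paraformaldehyde), C=O
Why: Zirconium-catalysed carboalumination (Negishi) adds CH3–Al syn across the terminal alkyne with the methyl on the internal carbon, and the alkenylalane is hydroxymethylated with retention, so only the (E)-trisubstituted allylic alcohol should form.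

Step 2
Reactants: 3 (2E)-5-(TBS-oxy)-3-methylpent-2-en-1-ol; 4 itaconic anhydride
Product: 5 4-[(2E)-5-(TBS-oxy)-3-methylpent-2-en-1-yl] hydrogen 2-methylidenebutanedioate
Conditions: toluene, 80 °C
Reagents that add atoms: none
Why: Alcoholysis of itaconic anhydride opens the non-conjugated carbonyl, which gives the 4-monoester and leaves the acrylic acid (the future C15) free.

Step 3
Reactants: 5 4-[(2E)-5-(TBS-oxy)-3-methylpent-2-en-1-yl] hydrogen 2-methylidenebutanedioate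
Product: 7 (2E)-5-(TBS-oxy)-3-methylpent-2-en-1-yl 3-(hydroxymethyl)but-3-enoate, via mixed carbonic anhydride 6 (not isolated)
Conditions: i-BuOCOCl, N-methylmorpholine, THF, −15 °C; then NaBH4, THF/H2O, −15 → 0 °C
Reagents that add atoms: none
Why: Activation as the mixed carbonic anhydride lets NaBH4 reduce the acid by 1,2-addition to the primary allylic alcohol while the ester and the alkenes stay untouched.

Step 4
Reactants: 7 (2E)-5-(TBS-oxy)-3-methylpent-2-en-1-yl 3-(hydroxymethyl)but-3-enoate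
Product: 8 (2E)-5-(TBS-oxy)-3-methylpent-2-en-1-yl 3-[(TBDPS-oxy)methyl]but-3-enoate
Conditions: TBDPSCl, imidazole, CH2Cl2, 0 °C → rt
Reagents that add atoms: tert-butyl(chloro)diphenylsilane, CC(C)(C)[Si](Cl)(c1ccccc1)c1ccccc1
Why: Standard silylation of the primary alcohol, with the TBDPS group chosen because it outlives the later acidic removal of the TBS and TES ethers.

Step 5
Reactants: 8 (2E)-5-(TBS-oxy)-3-methylpent-2-en-1-yl 3-[(TBDPS-oxy)methyl]but-3-enoate
Product: 10 (2R,3S)-5-(TBS-oxy)-2-[3-(TBDPS-oxy)prop-1-en-2-yl]-3-ethenyl-3-methylpentanoic acid, via boron ketene acetal 9 (not isolated)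
Conditions: (4R,5R)-2-bromo-1,3-bis{[3,5-bis(trifluoromethyl)phenyl]sulfonyl}-4,5-diphenyl-1,3,2-diazaborolidine, Et3N, toluene/hexane, −78 °C → 4 °C; aq. work-up
Reagents that add atoms: none
Why: Ireland–Claisen rearrangement of a boron ketene acetal made by soft enolisation, in which the chair transition state with the (E)-alkene (C9 chain equatorial, methyl axial) and the enolate geometry with the alkenyl group trans to O–B fix C5 relative to C10, and the C2-symmetric sulfonamide ligand on boron selects the enolate face and so the absolute configuration.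

Step 6
Reactants: 10 (2R,3S)-5-(TBS-oxy)-2-[3-(TBDPS-oxy)prop-1-en-2-yl]-3-ethenyl-3-methylpentanoic acid
Product: 12 (2R,3S)-5-(TBS-oxy)-2-[3-(TBDPS-oxy)prop-1-en-2-yl]-3-ethenyl-N-methoxy-N,3-dimethylpentanamide, via acyl imidazole 11 (not isolated)
Conditions: CDI, CH2Cl2, rt; then MeNH(OMe)·HCl, rt → 35 °C
Reagents that add atoms: N,O-dimethylhydroxylamine hydrochloride, CNOC.Cl
Why: Weinreb amide formation through the acyl imidazole needs no added base, which protects the allylic α-stereocentre C5 from epimerisation.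

Step 7
Reactants: 12 (2R,3S)-5-(TBS-oxy)-2-[3-(TBDPS-oxy)prop-1-en-2-yl]-3-ethenyl-N-methoxy-N,3-dimethylpentanamide; 13 3,3,3-triethoxyprop-1-yne
Product: 15 ethyl (5R,6S)-8-(TBS-oxy)-5-[3-(TBDPS-oxy)prop-1-en-2-yl]-6-ethenyl-6-methyl-4-oxooct-2-ynoate, via orthoester ynone 14 (not isolated)
Conditions: 13, n-BuLi, THF, −78 °C; add 12, −78 → −10 °C; then cold 0.5 M HCl, THF, 0 °C
Reagents that add atoms: water, O
Why: The lithium acetylide of the orthoester (a propiolate anion equivalent that tolerates warming) adds once to the Weinreb amide through the chelated tetrahedral intermediate, and the acidic work-up releases the ynone and hydrolyses the orthoester to the ethyl ester.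

Step 8
Reactants: 15 ethyl (5R,6S)-8-(TBS-oxy)-5-[3-(TBDPS-oxy)prop-1-en-2-yl]-6-ethenyl-6-methyl-4-oxooct-2-ynoate
Product: 16 ethyl (4S,5R,6S)-8-(TBS-oxy)-5-[3-(TBDPS-oxy)prop-1-en-2-yl]-6-ethenyl-4-hydroxy-6-methyloct-2-ynoate
Conditions: RuCl[(S,S)-TsDPEN](p-cymene) (3 mol%), HCO2H/Et3N (5:2), CH2Cl2, 0 °C → rt
Reagents that add atoms: none
Why: Noyori-type asymmetric transfer hydrogenation of an alkynyl ketone, in which the alkynyl group takes the place of the aryl group of the usual model so that the (S,S)-ligand should give the (4S)-carbinol, which is also the Felkin–Anh outcome of hydride attack anti to the quaternary C10, so catalyst and substrate reinforce each other in setting C6.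

Step 9
Reactants: 16 ethyl (4S,5R,6S)-8-(TBS-oxy)-5-[3-(TBDPS-oxy)prop-1-en-2-yl]-6-ethenyl-4-hydroxy-6-methyloct-2-ynoate
Product: 19 (5R)-5-[(3R,4S)-2-[(TBDPS-oxy)methyl]-4-ethenyl-6-hydroxy-4-methylhex-1-en-3-yl]furan-2(5H)-one, via (Z)-hydroxy enoate 17 (not isolated), via TBS-protected butenolide 18 (not isolated)
Conditions: H2 (1 atm), Pd/CaCO3/Pb(OAc)2 (Lindlar), quinoline, EtOAc, rt; filter; then PPTS, MeOH, rt
Reagents that add atoms: none
Why: cis-Semihydrogenation of the ynoate over the lead-poisoned Pd/CaCO3 catalyst gives the (Z)-γ-hydroxy enoate, which lactonises to the butenolide, and the same mildly acidic methanol removes the primary TBS ether while the TBDPS ether survives.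

Step 10
Reactants: 19 (5R)-5-[(3R,4S)-2-[(TBDPS-oxy)methyl]-4-ethenyl-6-hydroxy-4-methylhex-1-en-3-yl]furan-2(5H)-one
Product: 20 (3S,4R)-5-[(TBDPS-oxy)methyl]-3-ethenyl-3-methyl-4-[(2R)-5-oxo-2,5-dihydrofuran-2-yl]hex-5-enal
Conditions: Dess–Martin periodinane, CH2Cl2, 0 °C → rt
Reagents that add atoms: none
Why: Dess–Martin oxidation of the primary alcohol runs under neutral conditions, which spares the base-labile γ-centre (C6) of the butenolide.

Step 11
Reactants: 20 (3S,4R)-5-[(TBDPS-oxy)methyl]-3-ethenyl-3-methyl-4-[(2R)-5-oxo-2,5-dihydrofuran-2-yl]hex-5-enal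
Product: 21 (3aR,4S,6S,7R,7aS)-7-[3-(TBDPS-oxy)prop-1-en-2-yl]-6-ethenyl-4-hydroxy-6-methylhexahydro-1-benzofuran-2(3H)-one
Conditions: SmI2 (2.5 equiv), MeOH (4 equiv), THF, −78 °C, 0.01 M
Reagents that add atoms: none
Why: SmI2 reduces the aldehyde C8 to a samarium ketyl, which adds to C7, the β-carbon of the butenolide, and a second electron transfer turns the α-lactone radical at C11 into a samarium enolate that MeOH protonates. The closest known reaction type is the SmI2 ketyl–olefin cyclisation of aldehydes onto α,β-unsaturated esters and lactones. The cyclohexane ring C5–C10 closes through the C7–C8 bond in a 6-exo-trig mode, helped by the gem-disubstituted C10. C7 is controlled by the butenolide ring: C6 already holds the tether on one face of the planar lactone, so the ketyl can reach C7 only from that face and the ring fusion must be cis (C11 β, cis to O6). C8 is formed without reliable control (the samarium-bound oxygen should prefer the equatorial 8α position shown; any 8β epimer is compound 23) and is reset in steps 12 and 13. The step needs chemoselectivity for the electron-poor butenolide over the two unactivated alkenes, which the nucleophilic ketyl without HMPA should provide, and base-free conditions that leave C6 untouched.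

Step 12
Reactants: 21 (3aR,4S,6S,7R,7aS)-7-[3-(TBDPS-oxy)prop-1-en-2-yl]-6-ethenyl-4-hydroxy-6-methylhexahydro-1-benzofuran-2(3H)-one
Product: 22 (3aS,6S,7R,7aS)-7-[3-(TBDPS-oxy)prop-1-en-2-yl]-6-ethenyl-6-methyltetrahydro-1-benzofuran-2,4(3H,5H)-dione
Conditions: Dess–Martin periodinane, CH2Cl2, 0 °C → rt
Reagents that add atoms: none
Why: Dess–Martin oxidation converges both C8 epimers on one ketone under base-free conditions, which matters because this β-acyloxy ketone would open by retro-oxa-Michael reaction with base.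

Step 13
Reactants: 22 (3aS,6S,7R,7aS)-7-[3-(TBDPS-oxy)prop-1-en-2-yl]-6-ethenyl-6-methyltetrahydro-1-benzofuran-2,4(3H,5H)-dione
Product: 23 (3aR,4R,6S,7R,7aS)-7-[3-(TBDPS-oxy)prop-1-en-2-yl]-6-ethenyl-4-hydroxy-6-methylhexahydro-1-benzofuran-2(3H)-one
Conditions: NaBH4, CeCl3·7H2O, MeOH/THF, −78 °C
Reagents that add atoms: none
Why: Luche-type reduction, in which the favoured chair of the cis-fused lactone (C4 unit and C11 equatorial, C10 methyl and O6 axial on the β face) blocks axial approach to C8 by the 1,3-diaxial methyl and lactone oxygen and by the lactone ring on the concave face, so hydride should arrive from the α face and give the axial 8β-alcohol.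

Step 14
Reactants: 23 (3aR,4R,6S,7R,7aS)-7-[3-(TBDPS-oxy)prop-1-en-2-yl]-6-ethenyl-4-hydroxy-6-methylhexahydro-1-benzofuran-2(3H)-one
Product: 24 (3aS,4R,6S,7R,7aS)-7-[3-(TBDPS-oxy)prop-1-en-2-yl]-6-ethenyl-6-methyl-4-(TES-oxy)hexahydro-1-benzofuran-2(3H)-one
Conditions: TESOTf, 2,6-lutidine, CH2Cl2, −78 °C
Reagents that add atoms: triethylsilyl trifluoromethanesulfonate, CC[Si](CC)(CC)OS(=O)(=O)C(F)(F)F
Why: Silylation of the hindered axial alcohol with the reactive triflate keeps the C8 oxygen from attacking the lactone during the enolate chemistry of step 15.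

Step 15
Reactants: 24 (3aS,4R,6S,7R,7aS)-7-[3-(TBDPS-oxy)prop-1-en-2-yl]-6-ethenyl-6-methyl-4-(TES-oxy)hexahydro-1-benzofuran-2(3H)-one
Product: 27 (3aS,4R,6S,7R,7aS)-7-[3-(TBDPS-oxy)prop-1-en-2-yl]-6-ethenyl-6-methyl-3-methylidene-4-(TES-oxy)hexahydro-1-benzofuran-2(3H)-one, via Mannich base 25 (not isolated), via ammonium iodide 26 (not isolated)
Conditions: LiN(i-Pr)2, THF, −78 °C; CH2=NMe2+ I−, −78 → 0 °C; then MeI, MeOH, rt; then aq. NaHCO3/CH2Cl2
Reagents that add atoms: N,N-dimethylmethyleneiminium iodide (Eschenmoser's salt), C=[N+](C)C.[I-]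
Why: Classical α-methylenation of a γ-lactone, in which the lithium enolate is aminomethylated (Mannich reaction), the amine is quaternised and the ammonium salt eliminates trimethylamine to give the exocyclic alkene C11=C13.

Step 16
Reactants: 27 (3aS,4R,6S,7R,7aS)-7-[3-(TBDPS-oxy)prop-1-en-2-yl]-6-ethenyl-6-methyl-3-methylidene-4-(TES-oxy)hexahydro-1-benzofuran-2(3H)-one
Product: 28 (3aR,4R,6S,7R,7aS)-7-[3-(TBDPS-oxy)prop-1-en-2-yl]-6-ethenyl-4-hydroxy-6-methyl-3-methylidenehexahydro-1-benzofuran-2(3H)-one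
Conditions: PPTS, MeOH/CH2Cl2, rt
Reagents that add atoms: none
Why: Acid-catalysed methanolysis removes the secondary TES ether, while the primary TBDPS ether is far more stable to acid and stays.

Step 17
Reactants: 29 methyl (2S)-3-hydroxy-2-methylpropanoate
Product: 30 methyl (2S)-3-(TBS-oxy)-2-methylpropanoate
Conditions: TBSCl, imidazole, CH2Cl2, 0 °C → rt
Reagents that add atoms: tert-butyl(chloro)dimethylsilane, CC(C)(C)[Si](C)(C)Cl
Why: Standard silylation of the primary alcohol of the Roche ester, which carries the side-chain stereocentre unchanged.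

Step 18
Reactants: 30 methyl (2S)-3-(TBS-oxy)-2-methylpropanoate
Product: 31 (2S)-3-(TBS-oxy)-2-methylpropanoic acid
Conditions: LiOH, THF/H2O, 0 °C; then 1 M HCl to pH 3
Reagents that add atoms: lithium hydroxide, [Li+].[OH-]
Why: Saponification at 0 °C is mild enough that α-epimerisation and β-elimination of the silyloxy ester should stay slow.

Step 19
Reactants: 28 (3aR,4R,6S,7R,7aS)-7-[3-(TBDPS-oxy)prop-1-en-2-yl]-6-ethenyl-4-hydroxy-6-methyl-3-methylidenehexahydro-1-benzofuran-2(3H)-one; 31 (2S)-3-(TBS-oxy)-2-methylpropanoic acid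
Product: 33 (3aR,4R,6S,7R,7aS)-7-[3-(TBDPS-oxy)prop-1-en-2-yl]-6-ethenyl-6-methyl-3-methylidene-2-oxooctahydro-1-benzofuran-4-yl (2S)-3-(TBS-oxy)-2-methylpropanoate, via mixed anhydride 32 (not isolated)
Conditions: 31, 2,4,6-trichlorobenzoyl chloride, Et3N, THF, rt; then 28, DMAP, toluene, rt
Reagents that add atoms: none
Why: Yamaguchi esterification through the mixed anhydride suits hindered secondary alcohols and acylates the only free hydroxyl (O8) with retention at both stereocentres.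

Step 20
Reactants: 33 (3aR,4R,6S,7R,7aS)-7-[3-(TBDPS-oxy)prop-1-en-2-yl]-6-ethenyl-6-methyl-3-methylidene-2-oxooctahydro-1-benzofuran-4-yl (2S)-3-(TBS-oxy)-2-methylpropanoate
Product: 34 (3aR,4R,6S,7R,7aS)-6-ethenyl-7-(3-hydroxyprop-1-en-2-yl)-6-methyl-3-methylidene-2-oxooctahydro-1-benzofuran-4-yl (2S)-3-hydroxy-2-methylpropanoate
Conditions: HF·pyridine, pyridine, THF, 0 °C → rt
Reagents that add atoms: none
Why: Buffered HF·pyridine cleaves both silyl ethers under conditions that leave the lactone and the ester intact.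

Step 21
Reactants: 34 (3aR,4R,6S,7R,7aS)-6-ethenyl-7-(3-hydroxyprop-1-en-2-yl)-6-methyl-3-methylidene-2-oxooctahydro-1-benzofuran-4-yl (2S)-3-hydroxy-2-methylpropanoate
Product: 35 (5R,6S,7S,8R,10S)-6,15-dihydroxy-8-{[(2S)-3-hydroxy-2-methylpropanoyl]oxy}elema-1,3,11(13)-trien-12-oic acid
Conditions: LiOH (1.1 equiv), THF/H2O, 0 °C; then cold dilute HCl to pH 5
Reagents that add atoms: lithium hydroxide, [Li+].[OH-]
Why: Hydroxide should open the γ-lactone much faster than it attacks the α-branched ester on the hindered axial oxygen, which frees the 6-hydroxyl and the C12 carboxylate together, and acidification only to pH 5 in the cold should give the free hydroxy acid without relactonisation.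

**Compound list**

1 | tert-butyl(but-3-yn-1-yloxy)dimethylsilane | C#CCCO[Si](C)(C)C(C)(C)C | starting material
2 | [(1E)-4-{[tert-butyl(dimethyl)silyl]oxy}-2-methylbut-1-en-1-yl](dimethyl)alane | C[Al](C)/C=C(\C)CCO[Si](C)(C)C(C)(C)C | intermediate
3 | (2E)-5-{[tert-butyl(dimethyl)silyl]oxy}-3-methylpent-2-en-1-ol | OC/C=C(\C)CCO[Si](C)(C)C(C)(C)C | intermediate
4 | itaconic anhydride (3-methylideneoxolane-2,5-dione) | C=C1CC(=O)OC1=O | starting material
5 | 4-{[(2E)-5-{[tert-butyl(dimethyl)silyl]oxy}-3-methylpent-2-en-1-yl]oxy}-2-methylidene-4-oxobutanoic acid | C=C(CC(=O)OC/C=C(\C)CCO[Si](C)(C)C(C)(C)C)C(=O)O | intermediate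
6 | mixed carbonic anhydride of 5 with isobutyl carbonate | C=C(CC(=O)OC/C=C(\C)CCO[Si](C)(C)C(C)(C)C)C(=O)OC(=O)OCC(C)C | intermediate
7 | (2E)-5-{[tert-butyl(dimethyl)silyl]oxy}-3-methylpent-2-en-1-yl 3-(hydroxymethyl)but-3-enoate | C=C(CO)CC(=O)OC/C=C(\C)CCO[Si](C)(C)C(C)(C)C | intermediate
8 | (2E)-5-{[tert-butyl(dimethyl)silyl]oxy}-3-methylpent-2-en-1-yl 3-({[tert-butyl(diphenyl)silyl]oxy}methyl)but-3-enoate | C=C(CO[Si](c1ccccc1)(c1ccccc1)C(C)(C)C)CC(=O)OC/C=C(\C)CCO[Si](C)(C)C(C)(C)C | intermediate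
9 | O-boryl ketene acetal of 8 (C5=C6 enolate, alkenyl group on C5 cis to the allyloxy group, boron in the (4R,5R)-diazaborolidine) | C=C(CO[Si](c1ccccc1)(c1ccccc1)C(C)(C)C)/C=C(\OC/C=C(\C)CCO[Si](C)(C)C(C)(C)C)OB1N(S(=O)(=O)c2cc(cc(c2)C(F)(F)F)C(F)(F)F)[C@H](c2ccccc2)[C@@H](c2ccccc2)N1S(=O)(=O)c1cc(cc(c1)C(F)(F)F)C(F)(F)F | intermediate
10 | (2R,3S)-5-{[tert-butyl(dimethyl)silyl]oxy}-2-[3-{[tert-butyl(diphenyl)silyl]oxy}prop-1-en-2-yl]-3-ethenyl-3-methylpentanoic acid | C=C[C@]([C@@H](C(=O)O)C(=C)CO[Si](c1ccccc1)(c1ccccc1)C(C)(C)C)(C)CCO[Si](C)(C)C(C)(C)C | intermediate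
11 | acyl imidazole of 10 | C=C[C@]([C@@H](C(=O)n1ccnc1)C(=C)CO[Si](c2ccccc2)(c2ccccc2)C(C)(C)C)(C)CCO[Si](C)(C)C(C)(C)C | intermediate
12 | (2R,3S)-5-{[tert-butyl(dimethyl)silyl]oxy}-2-[3-{[tert-butyl(diphenyl)silyl]oxy}prop-1-en-2-yl]-3-ethenyl-N-methoxy-N,3-dimethylpentanamide | C=C[C@]([C@@H](C(=O)N(C)OC)C(=C)CO[Si](c1ccccc1)(c1ccccc1)C(C)(C)C)(C)CCO[Si](C)(C)C(C)(C)C | intermediate
13 | 3,3,3-triethoxyprop-1-yne | C#CC(OCC)(OCC)OCC | starting material
14 | (5R,6S)-orthoester ynone (1,1,1-triethoxy analogue of 15) | C=C[C@]([C@@H](C(=O)C#CC(OCC)(OCC)OCC)C(=C)CO[Si](c1ccccc1)(c1ccccc1)C(C)(C)C)(C)CCO[Si](C)(C)C(C)(C)C | intermediate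
15 | ethyl (5R,6S)-8-{[tert-butyl(dimethyl)silyl]oxy}-5-[3-{[tert-butyl(diphenyl)silyl]oxy}prop-1-en-2-yl]-6-ethenyl-6-methyl-4-oxooct-2-ynoate | C=C[C@]([C@@H](C(=O)C#CC(=O)OCC)C(=C)CO[Si](c1ccccc1)(c1ccccc1)C(C)(C)C)(C)CCO[Si](C)(C)C(C)(C)C | intermediate
16 | ethyl (4S,5R,6S)-8-{[tert-butyl(dimethyl)silyl]oxy}-5-[3-{[tert-butyl(diphenyl)silyl]oxy}prop-1-en-2-yl]-6-ethenyl-4-hydroxy-6-methyloct-2-ynoate | C=C[C@]([C@@H]([C@H](O)C#CC(=O)OCC)C(=C)CO[Si](c1ccccc1)(c1ccccc1)C(C)(C)C)(C)CCO[Si](C)(C)C(C)(C)C | intermediate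
17 | ethyl (2Z,4R,5R,6S)-8-{[tert-butyl(dimethyl)silyl]oxy}-5-[3-{[tert-butyl(diphenyl)silyl]oxy}prop-1-en-2-yl]-6-ethenyl-4-hydroxy-6-methyloct-2-enoate | C=C[C@]([C@@H]([C@H](O)/C=C\C(=O)OCC)C(=C)CO[Si](c1ccccc1)(c1ccccc1)C(C)(C)C)(C)CCO[Si](C)(C)C(C)(C)C | intermediate
18 | (5R)-5-[(3R,4S)-6-{[tert-butyl(dimethyl)silyl]oxy}-2-({[tert-butyl(diphenyl)silyl]oxy}methyl)-4-ethenyl-4-methylhex-1-en-3-yl]furan-2(5H)-one | C=C[C@]([C@@H]([C@@H]1OC(=O)C=C1)C(=C)CO[Si](c1ccccc1)(c1ccccc1)C(C)(C)C)(C)CCO[Si](C)(C)C(C)(C)C | intermediate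
19 | (5R)-5-[(3R,4S)-2-({[tert-butyl(diphenyl)silyl]oxy}methyl)-4-ethenyl-6-hydroxy-4-methylhex-1-en-3-yl]furan-2(5H)-one | C=C[C@]([C@@H]([C@@H]1OC(=O)C=C1)C(=C)CO[Si](c1ccccc1)(c1ccccc1)C(C)(C)C)(C)CCO | intermediate
20 | (3S,4R)-5-({[tert-butyl(diphenyl)silyl]oxy}methyl)-3-ethenyl-3-methyl-4-[(2R)-5-oxo-2,5-dihydrofuran-2-yl]hex-5-enal | C=C[C@]([C@@H]([C@@H]1OC(=O)C=C1)C(=C)CO[Si](c1ccccc1)(c1ccccc1)C(C)(C)C)(C)CC=O | intermediate
21 | (3aR,4S,6S,7R,7aS)-7-[3-{[tert-butyl(diphenyl)silyl]oxy}prop-1-en-2-yl]-6-ethenyl-4-hydroxy-6-methylhexahydro-1-benzofuran-2(3H)-one (8α-alcohol, cis-fused lactone) | C=C[C@]1(C)C[C@H](O)[C@H]2CC(=O)O[C@H]2[C@H]1C(=C)CO[Si](c1ccccc1)(c1ccccc1)C(C)(C)C | intermediate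
22 | (3aS,6S,7R,7aS)-7-[3-{[tert-butyl(diphenyl)silyl]oxy}prop-1-en-2-yl]-6-ethenyl-6-methyltetrahydro-1-benzofuran-2,4(3H,5H)-dione | C=C[C@]1(C)CC(=O)[C@H]2CC(=O)O[C@H]2[C@H]1C(=C)CO[Si](c1ccccc1)(c1ccccc1)C(C)(C)C | intermediate
23 | (3aR,4R,6S,7R,7aS)-7-[3-{[tert-butyl(diphenyl)silyl]oxy}prop-1-en-2-yl]-6-ethenyl-4-hydroxy-6-methylhexahydro-1-benzofuran-2(3H)-one (8β-alcohol) | C=C[C@]1(C)C[C@@H](O)[C@H]2CC(=O)O[C@H]2[C@H]1C(=C)CO[Si](c1ccccc1)(c1ccccc1)C(C)(C)C | intermediate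
24 | (3aS,4R,6S,7R,7aS)-7-[3-{[tert-butyl(diphenyl)silyl]oxy}prop-1-en-2-yl]-6-ethenyl-6-methyl-4-[(triethylsilyl)oxy]hexahydro-1-benzofuran-2(3H)-one | C=C[C@]1(C)C[C@@H](O[Si](CC)(CC)CC)[C@H]2CC(=O)O[C@H]2[C@H]1C(=C)CO[Si](c1ccccc1)(c1ccccc1)C(C)(C)C | intermediate
25 | 3-[(dimethylamino)methyl] derivative of 24 (C3 epimers) | C=C[C@]1(C)C[C@@H](O[Si](CC)(CC)CC)[C@H]2C(CN(C)C)C(=O)O[C@H]2[C@H]1C(=C)CO[Si](c1ccccc1)(c1ccccc1)C(C)(C)C | intermediate
26 | trimethylammoniomethyl iodide derived from 25 | C=C[C@]1(C)C[C@@H](O[Si](CC)(CC)CC)[C@H]2C(C[N+](C)(C)C)C(=O)O[C@H]2[C@H]1C(=C)CO[Si](c1ccccc1)(c1ccccc1)C(C)(C)C.[I-] | intermediate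
27 | (3aS,4R,6S,7R,7aS)-7-[3-{[tert-butyl(diphenyl)silyl]oxy}prop-1-en-2-yl]-6-ethenyl-6-methyl-3-methylidene-4-[(triethylsilyl)oxy]hexahydro-1-benzofuran-2(3H)-one | C=C[C@]1(C)C[C@@H](O[Si](CC)(CC)CC)[C@H]2C(=C)C(=O)O[C@H]2[C@H]1C(=C)CO[Si](c1ccccc1)(c1ccccc1)C(C)(C)C | intermediate
28 | (3aR,4R,6S,7R,7aS)-7-[3-{[tert-butyl(diphenyl)silyl]oxy}prop-1-en-2-yl]-6-ethenyl-4-hydroxy-6-methyl-3-methylidenehexahydro-1-benzofuran-2(3H)-one | C=C[C@]1(C)C[C@@H](O)[C@H]2C(=C)C(=O)O[C@H]2[C@H]1C(=C)CO[Si](c1ccccc1)(c1ccccc1)C(C)(C)C | intermediate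
29 | methyl (2S)-3-hydroxy-2-methylpropanoate ((S)-Roche ester) | COC(=O)[C@@H](C)CO | starting material
30 | methyl (2S)-3-{[tert-butyl(dimethyl)silyl]oxy}-2-methylpropanoate | COC(=O)[C@@H](C)CO[Si](C)(C)C(C)(C)C | intermediate
31 | (2S)-3-{[tert-butyl(dimethyl)silyl]oxy}-2-methylpropanoic acid | OC(=O)[C@@H](C)CO[Si](C)(C)C(C)(C)C | intermediate
32 | mixed anhydride of 31 with 2,4,6-trichlorobenzoic acid | O=C(OC(=O)[C@@H](C)CO[Si](C)(C)C(C)(C)C)c1c(Cl)cc(Cl)cc1Cl | intermediate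
33 | (3aR,4R,6S,7R,7aS)-7-[3-{[tert-butyl(diphenyl)silyl]oxy}prop-1-en-2-yl]-6-ethenyl-6-methyl-3-methylidene-2-oxooctahydro-1-benzofuran-4-yl (2S)-3-{[tert-butyl(dimethyl)silyl]oxy}-2-methylpropanoate | C=C[C@]1(C)C[C@@H](OC(=O)[C@@H](C)CO[Si](C)(C)C(C)(C)C)[C@H]2C(=C)C(=O)O[C@H]2[C@H]1C(=C)CO[Si](c1ccccc1)(c1ccccc1)C(C)(C)C | intermediate
34 | (3aR,4R,6S,7R,7aS)-6-ethenyl-7-(3-hydroxyprop-1-en-2-yl)-6-methyl-3-methylidene-2-oxooctahydro-1-benzofuran-4-yl (2S)-3-hydroxy-2-methylpropanoate | C=C[C@]1(C)C[C@@H](OC(=O)[C@@H](C)CO)[C@H]2C(=C)C(=O)O[C@H]2[C@H]1C(=C)CO | intermediate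
35 | (5R,6S,7S,8R,10S)-6,15-dihydroxy-8-{[(2S)-3-hydroxy-2-methylpropanoyl]oxy}elema-1,3,11(13)-trien-12-oic acid | C=C[C@]1(C)C[C@@H](OC(=O)[C@@H](C)CO)[C@@H](C(=C)C(=O)O)[C@@H](O)[C@H]1C(=C)CO | target

**Step count**

Total step count: 21. Longest linear sequence: 19 steps (steps 1–16 and 19–21, from 1 to 35).

**Steps most likely to fail**

Step 11 (ring closure). The aldehyde may be reduced to the primary alcohol or couple to a pinacol, or the butenolide may be reduced, before the ketyl adds to C7. The fallback closes the ring with an acyl radical in place of the ketyl and sets out from aldehyde 20. Oxidation (NaClO2, NaH2PO4, 2-methylbut-2-ene) gives the carboxylic acid F1, and N-(phenylseleno)phthalimide with PBu3 in CH2Cl2 converts it into the Se-phenyl selenoester F2. Bu3SnH and AIBN in benzene at 80 °C under high dilution should then add the acyl radical to C7 in the 6-exo mode and give ketone 22 directly, where the route continues with step 13.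

Step 5 (Ireland–Claisen). Enolate geometry or facial control at boron may be lost (low diastereo- or enantioselectivity), or the β,γ-double bond may migrate during enolisation. The fallback relies on relative control only, followed by resolution, and sets out from ester 8. Rearrangement through the kinetic silyl ketene acetal (LiN(i-Pr)2, Me3SiCl, THF, −78 °C → rt) passes through the same chair and should give the racemic acid F3 with the relative configuration of 10. Crystallisation with 1-phenylethylamine (enantiomer chosen so that the salt of 10 is the less soluble one) gives the diastereomerically pure ammonium salt F4, and acidification returns acid 10, where the route continues with step 6.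

Step 21 (final lactone opening). Hydroxide may also cleave the C8 ester or move it to O6, add to the exocyclic methylene, or the product may relactonise on acidification. The fallback protects the carboxyl as an allyl ester so that no hydroxide is used after acylation, and sets out from lactone 27. LiOH opens the lactone and the carboxylate is alkylated in the same flask with allyl bromide in DMF to the allyl ester F5 with free 6-OH. TBSOTf and 2,6-lutidine give the 6-O-TBS ether F6, PPTS in MeOH removes the TES group to give the 8-alcohol F7, and Yamaguchi esterification with acid 31 gives the C8 ester F8. HF·pyridine removes the three silyl groups to give the triol allyl ester F9, and Pd(PPh3)4 with morpholine cleaves the allyl ester under neutral conditions to the target 35.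

**Further compounds**

F1 | step 11 | (3S,4R)-5-({[tert-butyl(diphenyl)silyl]oxy}methyl)-3-ethenyl-3-methyl-4-[(2R)-5-oxo-2,5-dihydrofuran-2-yl]hex-5-enoic acid | C=C[C@]([C@@H]([C@@H]1OC(=O)C=C1)C(=C)CO[Si](c1ccccc1)(c1ccccc1)C(C)(C)C)(C)CC(=O)O
F2 | step 11 | Se-phenyl (3S,4R)-5-({[tert-butyl(diphenyl)silyl]oxy}methyl)-3-ethenyl-3-methyl-4-[(2R)-5-oxo-2,5-dihydrofuran-2-yl]hex-5-eneselenoate | C=C[C@]([C@@H]([C@@H]1OC(=O)C=C1)C(=C)CO[Si](c1ccccc1)(c1ccccc1)C(C)(C)C)(C)CC(=O)[Se]c1ccccc1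
F3 | step 5 | racemic (2R*,3S*)-acid (10 together with its enantiomer) | C=C[C@]([C@@H](C(=O)O)C(=C)CO[Si](c1ccccc1)(c1ccccc1)C(C)(C)C)(C)CCO[Si](C)(C)C(C)(C)C.C=C[C@@]([C@H](C(=O)O)C(=C)CO[Si](c1ccccc1)(c1ccccc1)C(C)(C)C)(C)CCO[Si](C)(C)C(C)(C)C
F4 | step 5 | 1-phenylethylammonium salt of acid 10 (amine drawn without its configuration) | C=C[C@]([C@@H](C(=O)[O-])C(=C)CO[Si](c1ccccc1)(c1ccccc1)C(C)(C)C)(C)CCO[Si](C)(C)C(C)(C)C.CC([NH3+])c1ccccc1
F5 | step 21 | prop-2-en-1-yl 15-(TBDPS-oxy)-6β-hydroxy-8β-(TES-oxy)elema-1,3,11(13)-trien-12-oate (5α-H, 7α-H, 10β-methyl) | C=C[C@]1(C)C[C@@H](O[Si](CC)(CC)CC)[C@@H](C(=C)C(=O)OCC=C)[C@@H](O)[C@H]1C(=C)CO[Si](c1ccccc1)(c1ccccc1)C(C)(C)C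
F6 | step 21 | prop-2-en-1-yl 15-(TBDPS-oxy)-6β-(TBS-oxy)-8β-(TES-oxy)elema-1,3,11(13)-trien-12-oate | C=C[C@]1(C)C[C@@H](O[Si](CC)(CC)CC)[C@@H](C(=C)C(=O)OCC=C)[C@@H](O[Si](C)(C)C(C)(C)C)[C@H]1C(=C)CO[Si](c1ccccc1)(c1ccccc1)C(C)(C)C
F7 | step 21 | prop-2-en-1-yl 15-(TBDPS-oxy)-6β-(TBS-oxy)-8β-hydroxyelema-1,3,11(13)-trien-12-oate | C=C[C@]1(C)C[C@@H](O)[C@@H](C(=C)C(=O)OCC=C)[C@@H](O[Si](C)(C)C(C)(C)C)[C@H]1C(=C)CO[Si](c1ccccc1)(c1ccccc1)C(C)(C)C
F8 | step 21 | prop-2-en-1-yl 15-(TBDPS-oxy)-6β-(TBS-oxy)-8β-{[(2S)-3-(TBS-oxy)-2-methylpropanoyl]oxy}elema-1,3,11(13)-trien-12-oate | C=C[C@]1(C)C[C@@H](OC(=O)[C@@H](C)CO[Si](C)(C)C(C)(C)C)[C@@H](C(=C)C(=O)OCC=C)[C@@H](O[Si](C)(C)C(C)(C)C)[C@H]1C(=C)CO[Si](c1ccccc1)(c1ccccc1)C(C)(C)C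
F9 | step 21 | prop-2-en-1-yl 6β,15-dihydroxy-8β-{[(2S)-3-hydroxy-2-methylpropanoyl]oxy}elema-1,3,11(13)-trien-12-oate | C=C[C@]1(C)C[C@@H](OC(=O)[C@@H](C)CO)[C@@H](C(=C)C(=O)OCC=C)[C@@H](O)[C@H]1C(=C)CO
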